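**Retrosynthetic overview**

1. Target 26 ⇐ protected (2S)-flavanone 25 (global MOM/TES removal) ⇐ (2S,4S)-flavan-4-ol 24 (C4–OH → C=O). The C4 carbinol is only a placeholder for the ketone.
2. 24 ⇐ anti-diol 23 by intramolecular Cu-catalysed O-arylation forming O1–C8a. The strategy rests on O1 bridging the benzylic C2 carbinol carbon and aromatic C8a of ring A: closing ring C from the arene side never breaks the labile C2–O bond.
3. 23 ⇐ β-hydroxy ketone 22 (hydroxyl-directed anti reduction) ⇐ enol silane 20 + chromene aldehyde 9 (catalytic enantioselective Mukaiyama aldol, sets C2).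
4. A-ring ketone 18 from 5-bromoresorcinol (Hoesch acetylation, MOM, iodination next to Br, Sonogashira with 2-methylbut-3-yn-2-ol, hydrogenation, TES). Aldehyde 9 from 4-bromoresorcinol and 3-methylbut-2-enoic acid (chromanone → chromene, Br → CHO).
5. Ring order: the chromene pyran ring on ring B first, the dihydropyranone ring C last.

Key step: step 15

Assumption: the antipode of the bisphosphoramide catalyst that gives Si-face attack in step 13 is fixed in a trial run (Mosher analysis of 22); both antipodes are available, and C4 of 23/24 is a sacrificial stereocentre erased in step 16.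

**Route**

Step 1
Reactants: 1 4-bromoresorcinol; 2 3-methylbut-2-enoic acid
Product: 3 6-bromo-7-hydroxy-2,2-dimethylchroman-4-one
Conditions: MeSO3H, P2O5 (Eaton's reagent), 60 °C
Reagents that add atoms: none
Why: Friedel–Crafts acylation at the one ring position that is para to a hydroxyl and not between the two (the site at which 4-bromoresorcinol also undergoes Pechmann condensation), followed by oxa-Michael addition of the neighbouring phenol to the aryl enone, should give the chromanone with bromine fixed at C6.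

Step 2
Reactants: 3 6-bromo-7-hydroxy-2,2-dimethylchroman-4-one
Product: 4 6-bromo-7-(methoxymethoxy)-2,2-dimethylchroman-4-one
Conditions: MOMCl, i-Pr2NEt, CH2Cl2, 0 °C → rt
Reagents that add atoms: chloromethyl methyl ether, COCCl
Why: Williamson-type O-alkylation of the acidic para-acyl phenol installs an acetal that tolerates the hydride, organolithium and aldol steps to come.

Step 3
Reactants: 4 6-bromo-7-(methoxymethoxy)-2,2-dimethylchroman-4-one
Product: 5 (±)-6-bromo-7-(methoxymethoxy)-2,2-dimethylchroman-4-ol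
Conditions: NaBH4, MeOH/THF, 0 °C → rt
Reagents that add atoms: none
Why: Borohydride reduction of an aryl ketone; the carbinol stereocentre is removed again in step 4, so no control is needed.

Step 4
Reactants: 5 (±)-6-bromo-7-(methoxymethoxy)-2,2-dimethylchroman-4-ol
Product: 7 6-bromo-7-(methoxymethoxy)-2,2-dimethyl-2H-chromene, via chroman-4-yl mesylate 6 (not isolated)
Conditions: MsCl, Et3N, CH2Cl2, 0 → 40 °C
Reagents that add atoms: none
Why: Sulfonylation–elimination; the mesylate at the 2,4-dioxygenated benzylic carbon ionises easily and loses the C3 proton to Et3N, a dehydration under non-acidic conditions that keep the MOM ether.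

Step 5
Reactants: 7 6-bromo-7-(methoxymethoxy)-2,2-dimethyl-2H-chromene
Product: 9 7-(methoxymethoxy)-2,2-dimethyl-2H-chromene-6-carbaldehyde, via C6 aryllithium 8 (not isolated)
Conditions: n-BuLi, THF, −78 °C; DMF, −78 → 0 °C; H2O
Reagents that add atoms: N,N-dimethylformamide, CN(C)C=O
Why: Bromine–lithium exchange followed by formylation with DMF places the aldehyde at C6, whereas directed lithiation of the MOM ether would go to C8.

Step 6
Reactants: 10 5-bromoresorcinol
Product: 12 1-(2-bromo-4,6-dihydroxyphenyl)ethanone, via aryl ketiminium chloride 11 (not isolated)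
Conditions: MeCN, ZnCl2, HCl (g), Et2O, 0 °C → rt; then H2O, 90 °C
Reagents that add atoms: acetonitrile, CC#N; water, O
Why: Houben–Hoesch acylation; the nitrilium electrophile should attack para to one hydroxyl and next to bromine (as orcinol reacts next to its methyl group) in preference to the doubly ortho C2, and hydrolysis of the ketiminium salt gives the methyl ketone.

Step 7
Reactants: 12 1-(2-bromo-4,6-dihydroxyphenyl)ethanone
Product: 13 1-[2-bromo-4,6-bis(methoxymethoxy)phenyl]ethanone
Conditions: MOMCl (3 equiv), i-Pr2NEt, CH2Cl2, 0 → 40 °C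
Reagents that add atoms: chloromethyl methyl ether, COCCl
Why: Twofold O-alkylation; the ortho bromine twists the acetyl group out of plane and weakens its hydrogen bond to the 6-OH, so both phenols should be etherified.

Step 8
Reactants: 13 1-[2-bromo-4,6-bis(methoxymethoxy)phenyl]ethanone
Product: 14 1-[2-bromo-3-iodo-4,6-bis(methoxymethoxy)phenyl]ethanone
Conditions: NIS, MeCN, rt
Reagents that add atoms: N-iodosuccinimide, O=C1CCC(=O)N1I
Why: Electrophilic aromatic iodination; C3 is para to the 6-OMOM and ortho to the 4-OMOM and should be preferred over C5 between the two acetal oxygens, as in the C5 halogenation of 2,4-dialkoxyacetophenones and the halogenation of 1-bromo-3,5-dialkoxybenzenes next to bromine.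

Step 9
Reactants: 14 1-[2-bromo-3-iodo-4,6-bis(methoxymethoxy)phenyl]ethanone; 15 2-methylbut-3-yn-2-ol
Product: 16 1-[2-bromo-3-(3-hydroxy-3-methylbut-1-yn-1-yl)-4,6-bis(methoxymethoxy)phenyl]ethanone
Conditions: PdCl2(PPh3)2 (3 mol %), CuI (5 mol %), Et3N, THF, 50 °C, degassed
Reagents that add atoms: none
Why: Sonogashira coupling; oxidative addition into C–I is much faster than into the neighbouring C–Br, so only the iodide is replaced, and the alkyne delivers all five carbons and the tertiary hydroxyl of the side chain.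

Step 10
Reactants: 16 1-[2-bromo-3-(3-hydroxy-3-methylbut-1-yn-1-yl)-4,6-bis(methoxymethoxy)phenyl]ethanone
Product: 17 1-[2-bromo-3-(3-hydroxy-3-methylbutyl)-4,6-bis(methoxymethoxy)phenyl]ethanone
Conditions: H2 (1 atm), PtO2, EtOAc, rt, stopped after uptake of 2 equiv
Reagents that add atoms: none
Why: Catalytic hydrogenation of the alkyne to the alkane; platinum is chosen over palladium because it hydrogenolyses aryl bromides only sluggishly, and the twisted di-ortho-substituted ketone is reduced far more slowly than the triple bond.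

Step 11
Reactants: 17 1-[2-bromo-3-(3-hydroxy-3-methylbutyl)-4,6-bis(methoxymethoxy)phenyl]ethanone
Product: 18 1-{2-bromo-4,6-bis(methoxymethoxy)-3-[3-methyl-3-(triethylsilyloxy)butyl]phenyl}ethanone
Conditions: TESCl, imidazole, DMAP (cat.), DMF, 40 °C
Reagents that add atoms: chlorotriethylsilane, CC[Si](Cl)(CC)CC
Why: Silylation of the tertiary alcohol, which must be masked because its alkoxide could later close a 2,2-dimethylchroman onto the same C–Br bond; the chloride is used instead of the triflate to spare the aryl MOM ethers.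

Step 12
Reactants: 18 1-{2-bromo-4,6-bis(methoxymethoxy)-3-[3-methyl-3-(triethylsilyloxy)butyl]phenyl}ethanone
Product: 20 {1-[2-bromo-4,6-bis(methoxymethoxy)-3-(3-methyl-3-triethylsilyloxybutyl)phenyl]ethenyloxy}trimethylsilane, via lithium enolate 19 (not isolated)
Conditions: LDA (commercial solution), THF, −78 °C; TMSCl, −78 → 0 °C; concentration, pentane, filtration
Reagents that add atoms: chlorotrimethylsilane, C[Si](C)(C)Cl
Why: Kinetic deprotonation of the methyl ketone (the only enolisable position, and no hydrogen ortho to bromine, so no aryne) followed by O-silylation of the enolate.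

Step 13
Reactants: 20 trimethylsilyl enol ether of 18; 9 7-(methoxymethoxy)-2,2-dimethyl-2H-chromene-6-carbaldehyde
Product: 22 (3S)-1-{2-bromo-4,6-bis(methoxymethoxy)-3-[3-methyl-3-(triethylsilyloxy)butyl]phenyl}-3-hydroxy-3-[7-(methoxymethoxy)-2,2-dimethyl-2H-chromen-6-yl]propan-1-one, via trichlorosilyl aldolate 21 (not isolated)
Conditions: SiCl4 (1.5 equiv), binaphthyldiamine-derived bisphosphoramide (5 mol %, Si-face-selective antipode), i-Pr2NEt (0.2 equiv), CH2Cl2, −78 °C; then sat. aq. NaHCO3
Reagents that add atoms: none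
Why: Lewis-base-activated, SiCl4-mediated enantioselective Mukaiyama aldol addition; the phosphoramide-bound trichlorosilyl cation binds the aldehyde and exposes its Si face to the enol silane, so the carbinol carbon (the future C2) should be set as S under catalyst control.

Step 14
Reactants: 22 (3S)-β-hydroxy ketone
Product: 23 (1S,3S)-1-{2-bromo-4,6-bis(methoxymethoxy)-3-[3-methyl-3-(triethylsilyloxy)butyl]phenyl}-3-[7-(methoxymethoxy)-2,2-dimethyl-2H-chromen-6-yl]propane-1,3-diol (anti)
Conditions: Me4NBH(OAc)3, MeCN/AcOH (1:1), −30 → −20 °C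
Reagents that add atoms: none
Why: Evans–Saksena hydroxyl-directed reduction; exchange of an acetate for the C3 hydroxyl gives an alkoxyborohydride that delivers hydride intramolecularly through a chair-like transition state, which should set C1 as S (1,3-anti) under control of the C3 stereocentre.

Step 15
Reactants: 23 anti-(1S,3S)-diol
Product: 24 (2S,4S)-5,7-bis(methoxymethoxy)-2-[7-(methoxymethoxy)-2,2-dimethyl-2H-chromen-6-yl]-8-[3-methyl-3-(triethylsilyloxy)butyl]chroman-4-ol (2,4-cis)
Conditions: CuI (10 mol %), 3,4,7,8-tetramethyl-1,10-phenanthroline (20 mol %), Cs2CO3 (2 equiv), toluene, 110 °C, Ar, degassed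
Reagents that add atoms: none
Why: Ullmann-type intramolecular O-arylation: the phenanthroline-ligated copper(I) alkoxide formed at the C3 hydroxyl (the future O1) activates the neighbouring C–Br bond by oxidative addition, and reductive elimination forms the O1–C8a aryl ether. The closest known reaction is the copper-catalysed coupling of aryl bromides with secondary alcohols and its intramolecular version that gives chromans. Ring C, the only ring formed, closes as a six-membered ring by 6-exo attack of the tethered oxygen on the aryl carbon. No stereocentre is created: C2 keeps its S configuration because only the O–H bond of the carbinol is broken, never its C–O bond, and C4 is a spectator, so the anti-diol gives the 2,4-cis flavan-4-ol. The step needs selectivity among three oxygen nucleophiles and between C–O coupling and loss of bromine; the C1 hydroxyl could only close a four-membered ring, the tertiary alcohol is silylated, and copper alkoxides, unlike palladium alkoxides, do not readily undergo β-hydride elimination.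

Step 16
Reactants: 24 (2S,4S)-flavan-4-ol
Product: 25 (2S)-5,7-bis(methoxymethoxy)-2-[7-(methoxymethoxy)-2,2-dimethyl-2H-chromen-6-yl]-8-[3-methyl-3-(triethylsilyloxy)butyl]chroman-4-one
Conditions: Dess–Martin periodinane, NaHCO3, CH2Cl2, 0 °C → rt
Reagents that add atoms: none
Why: Dess–Martin oxidation of the benzylic secondary alcohol under buffered neutral conditions, which should leave the C2–O1 bond, the chromene, the acetals and the silyl ether untouched while erasing the auxiliary C4 stereocentre.

Step 17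
Reactants: 25 protected (2S)-flavanone
Product: 26 (2S)-5,7-dihydroxy-2-(7-hydroxy-2,2-dimethyl-2H-chromen-6-yl)-8-(3-hydroxy-3-methylbutyl)chroman-4-one (target, CNP0423488.1)
Conditions: 3 M aq. HCl, MeOH/THF, rt, stopped at full conversion
Reagents that add atoms: none
Why: Acid-catalysed acetal exchange of the three MOM ethers with methanol and solvolysis of the triethylsilyl ether; room temperature and short exposure are chosen so that neither acid-induced opening at C2–O1 nor ionisation of the tertiary alcohol should set in.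

**Compound list**

1 | 4-bromoresorcinol | Oc1ccc(Br)c(O)c1 | starting material
2 | 3-methylbut-2-enoic acid | CC(C)=CC(O)=O | starting material
3 | 6-bromo-7-hydroxy-2,2-dimethylchroman-4-one | CC1(C)CC(=O)c2cc(Br)c(O)cc2O1 | intermediate
4 | 6-bromo-7-(methoxymethoxy)-2,2-dimethylchroman-4-one | COCOc1cc2OC(C)(C)CC(=O)c2cc1Br | intermediate
5 | (±)-6-bromo-7-(methoxymethoxy)-2,2-dimethylchroman-4-ol | COCOc1cc2OC(C)(C)CC(O)c2cc1Br | intermediate
6 | (±)-6-bromo-7-(methoxymethoxy)-2,2-dimethylchroman-4-yl methanesulfonate | COCOc1cc2OC(C)(C)CC(OS(C)(=O)=O)c2cc1Br | intermediate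
7 | 6-bromo-7-(methoxymethoxy)-2,2-dimethyl-2H-chromene | COCOc1cc2OC(C)(C)C=Cc2cc1Br | intermediate
8 | [7-(methoxymethoxy)-2,2-dimethyl-2H-chromen-6-yl]lithium | COCOc1cc2OC(C)(C)C=Cc2cc1[Li] | intermediate
9 | 7-(methoxymethoxy)-2,2-dimethyl-2H-chromene-6-carbaldehyde | COCOc1cc2OC(C)(C)C=Cc2cc1C=O | intermediate
10 | 5-bromoresorcinol | Oc1cc(O)cc(Br)c1 | starting material
11 | 1-(2-bromo-4,6-dihydroxyphenyl)ethan-1-iminium chloride | CC(=[NH2+])c1c(O)cc(O)cc1Br.[Cl-] | intermediate
12 | 1-(2-bromo-4,6-dihydroxyphenyl)ethanone | CC(=O)c1c(O)cc(O)cc1Br | intermediate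
13 | 1-[2-bromo-4,6-bis(methoxymethoxy)phenyl]ethanone | CC(=O)c1c(OCOC)cc(OCOC)cc1Br | intermediate
14 | 1-[2-bromo-3-iodo-4,6-bis(methoxymethoxy)phenyl]ethanone | CC(=O)c1c(OCOC)cc(OCOC)c(I)c1Br | intermediate
15 | 2-methylbut-3-yn-2-ol | CC(C)(O)C#C | starting material
16 | 1-[2-bromo-3-(3-hydroxy-3-methylbut-1-yn-1-yl)-4,6-bis(methoxymethoxy)phenyl]ethanone | CC(=O)c1c(OCOC)cc(OCOC)c(C#CC(C)(C)O)c1Br | intermediate
17 | 1-[2-bromo-3-(3-hydroxy-3-methylbutyl)-4,6-bis(methoxymethoxy)phenyl]ethanone | CC(=O)c1c(OCOC)cc(OCOC)c(CCC(C)(C)O)c1Br | intermediate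
18 | 1-{2-bromo-4,6-bis(methoxymethoxy)-3-[3-methyl-3-(triethylsilyloxy)butyl]phenyl}ethanone | CC[Si](CC)(CC)OC(C)(C)CCc1c(OCOC)cc(OCOC)c(C(C)=O)c1Br | intermediate
19 | lithium enolate of 18 | C=C(O[Li])c1c(OCOC)cc(OCOC)c(CCC(C)(C)O[Si](CC)(CC)CC)c1Br | intermediate
20 | trimethylsilyl enol ether of 18 | C=C(O[Si](C)(C)C)c1c(OCOC)cc(OCOC)c(CCC(C)(C)O[Si](CC)(CC)CC)c1Br | intermediate
21 | (3S)-trichlorosilyl aldolate of 22 | CC(C)(O[Si](CC)(CC)CC)CCc1c(OCOC)cc(OCOC)c(C(=O)C[C@H](O[Si](Cl)(Cl)Cl)c2cc3c(cc2OCOC)OC(C)(C)C=C3)c1Br | intermediate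
22 | (3S)-1-{2-bromo-4,6-bis(methoxymethoxy)-3-[3-methyl-3-(triethylsilyloxy)butyl]phenyl}-3-hydroxy-3-[7-(methoxymethoxy)-2,2-dimethyl-2H-chromen-6-yl]propan-1-one | CC(C)(O[Si](CC)(CC)CC)CCc1c(OCOC)cc(OCOC)c(C(=O)C[C@H](O)c2cc3c(cc2OCOC)OC(C)(C)C=C3)c1Br | intermediate
23 | (1S,3S)-1-{2-bromo-4,6-bis(methoxymethoxy)-3-[3-methyl-3-(triethylsilyloxy)butyl]phenyl}-3-[7-(methoxymethoxy)-2,2-dimethyl-2H-chromen-6-yl]propane-1,3-diol | CC(C)(O[Si](CC)(CC)CC)CCc1c(OCOC)cc(OCOC)c([C@@H](O)C[C@H](O)c2cc3c(cc2OCOC)OC(C)(C)C=C3)c1Br | intermediate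
24 | (2S,4S)-5,7-bis(methoxymethoxy)-2-[7-(methoxymethoxy)-2,2-dimethyl-2H-chromen-6-yl]-8-[3-methyl-3-(triethylsilyloxy)butyl]chroman-4-ol | CC(C)(O[Si](CC)(CC)CC)CCc1c(OCOC)cc(OCOC)c2c1O[C@H](c1cc3c(cc1OCOC)OC(C)(C)C=C3)C[C@@H]2O | intermediate
25 | (2S)-5,7-bis(methoxymethoxy)-2-[7-(methoxymethoxy)-2,2-dimethyl-2H-chromen-6-yl]-8-[3-methyl-3-(triethylsilyloxy)butyl]chroman-4-one | CC(C)(O[Si](CC)(CC)CC)CCc1c(OCOC)cc(OCOC)c2c1O[C@H](c1cc3c(cc1OCOC)OC(C)(C)C=C3)CC2=O | intermediate
26 | (2S)-5,7-dihydroxy-2-(7-hydroxy-2,2-dimethyl-2H-chromen-6-yl)-8-(3-hydroxy-3-methylbutyl)chroman-4-one | CC(C)(O)CCc1c(O)cc(O)c2c1O[C@H](c1cc3c(cc1O)OC(C)(C)C=C3)CC2=O | target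

**Step count**

Total: 17 steps. Longest linear sequence: 12 steps (steps 6–17, from 5-bromoresorcinol). The aldehyde branch (steps 1–5) joins at step 13.

**Steps most likely to fail**

1. Step 15 (aryl ether closure). Oxidative addition of copper into the C–Br bond, flanked by the side chain and the carbinol arm, may be too slow at 110 °C. Hydrodebromination or oxidation of the free benzylic alkoxides could then overtake ring closure. The fallback switches to palladium and blocks the second hydroxyl. It sets out from 22. Evans–Tishchenko reduction (PhCHO, cat. SmI2, THF, −10 °C) should give the anti-(1S,3S)-diol 3-O-benzoate F1, with the ester on the chromenyl carbinol oxygen and the A-ring carbinol free. TESCl/imidazole/DMAP would give the C1 triethylsilyl ether benzoate F2. DIBAL-H at −78 °C would remove the ester to give the C1-silylated C3 alcohol F3. Pd(OAc)2 with 2-(di-tert-butylphosphino)-1,1′-binaphthyl and Cs2CO3 in toluene at 70 °C (Buchwald-type intramolecular etherification) closes the same O1–C8a bond to give the 4-O-triethylsilyl flavan F4. With O4 silylated, no palladium alkoxide can form next to the metal at C4. TBAF/AcOH removes both silyl groups to give the flavan-4-ol with free tertiary alcohol F5. Dess–Martin oxidation gives the tris-MOM flavanone with free tertiary alcohol F6. The acid treatment of step 17 then leads straight to 26, where the fallback rejoins the route.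

2. Step 13 (enantioselective aldol). Facial selectivity may be poor, because the catalyst pocket has to accommodate a di-ortho-substituted enol silane and an aldehyde whose ortho-OMOM group can compete for silicon. Chlorosilane-derived acid may also cause partial loss of acetals. The fallback separates C–C bond formation from stereocontrol. It sets out from 18 and 9. The lithium enolate of 18 (LDA, THF, −78 °C) adds to 9 to give the racemic β-hydroxy ketone F7. Dess–Martin oxidation gives the 1,3-diketone F8. Noyori transfer hydrogenation with RuCl[(S,S)-TsDPEN](p-cymene) and HCO2H/Et3N should reduce only the unhindered chromenyl carbonyl, with the S sense known for aryl ketones, and the di-ortho-substituted A-ring carbonyl should stay. The fallback returns to the route at 22; any over-reduced material would be the catalyst-controlled anti-diol 23 itself.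

3. Step 17 (global deprotection). Under protic acid the 2′,4′-dioxygenated benzylic C2–O1 bond may ionise and reclose, eroding the configuration at C2. The tertiary alcohol may also ionise and be trapped by the 7-OH as a dimethylchroman. The fallback replaces protic acidolysis by two orthogonal non-protic steps. It sets out from 25. TMSOTf/2,2′-bipyridyl in CH2Cl2 at 0 °C, then water, converts the aryl MOM ethers through aryl silyl ethers into phenols and should give the tertiary triethylsilyl ether of the target F9. HF·pyridine in THF/pyridine at 0 °C then removes the silyl group, and the fallback returns to the route at 26.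

**Further compounds**

F1 | step 15 | (1S,3S)-3-{2-bromo-4,6-bis(methoxymethoxy)-3-[3-methyl-3-(triethylsilyloxy)butyl]phenyl}-3-hydroxy-1-[7-(methoxymethoxy)-2,2-dimethyl-2H-chromen-6-yl]propyl benzoate | CC(C)(O[Si](CC)(CC)CC)CCc1c(OCOC)cc(OCOC)c([C@@H](O)C[C@H](OC(=O)c2ccccc2)c2cc3c(cc2OCOC)OC(C)(C)C=C3)c1Br
F2 | step 15 | C1 triethylsilyl ether of F1 | CC(C)(O[Si](CC)(CC)CC)CCc1c(OCOC)cc(OCOC)c([C@@H](O[Si](CC)(CC)CC)C[C@H](OC(=O)c2ccccc2)c2cc3c(cc2OCOC)OC(C)(C)C=C3)c1Br
F3 | step 15 | (1S,3S)-3-{2-bromo-4,6-bis(methoxymethoxy)-3-[3-methyl-3-(triethylsilyloxy)butyl]phenyl}-1-[7-(methoxymethoxy)-2,2-dimethyl-2H-chromen-6-yl]-3-(triethylsilyloxy)propan-1-ol | CC(C)(O[Si](CC)(CC)CC)CCc1c(OCOC)cc(OCOC)c([C@@H](O[Si](CC)(CC)CC)C[C@H](O)c2cc3c(cc2OCOC)OC(C)(C)C=C3)c1Br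
F4 | step 15 | (2S,4S)-4-O-triethylsilyl ether of 24 | CC(C)(O[Si](CC)(CC)CC)CCc1c(OCOC)cc(OCOC)c2c1O[C@H](c1cc3c(cc1OCOC)OC(C)(C)C=C3)C[C@@H]2O[Si](CC)(CC)CC
F5 | step 15 | (2S,4S)-8-(3-hydroxy-3-methylbutyl)-5,7-bis(methoxymethoxy)-2-[7-(methoxymethoxy)-2,2-dimethyl-2H-chromen-6-yl]chroman-4-ol | CC(C)(O)CCc1c(OCOC)cc(OCOC)c2c1O[C@H](c1cc3c(cc1OCOC)OC(C)(C)C=C3)C[C@@H]2O
F6 | step 15 | (2S)-8-(3-hydroxy-3-methylbutyl)-5,7-bis(methoxymethoxy)-2-[7-(methoxymethoxy)-2,2-dimethyl-2H-chromen-6-yl]chroman-4-one | CC(C)(O)CCc1c(OCOC)cc(OCOC)c2c1O[C@H](c1cc3c(cc1OCOC)OC(C)(C)C=C3)CC2=O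
F7 | step 13 | racemic 22 | CC(C)(O[Si](CC)(CC)CC)CCc1c(OCOC)cc(OCOC)c(C(=O)CC(O)c2cc3c(cc2OCOC)OC(C)(C)C=C3)c1Br
F8 | step 13 | 1-{2-bromo-4,6-bis(methoxymethoxy)-3-[3-methyl-3-(triethylsilyloxy)butyl]phenyl}-3-[7-(methoxymethoxy)-2,2-dimethyl-2H-chromen-6-yl]propane-1,3-dione | CC(C)(O[Si](CC)(CC)CC)CCc1c(OCOC)cc(OCOC)c(C(=O)CC(=O)c2cc3c(cc2OCOC)OC(C)(C)C=C3)c1Br
F9 | step 17 | (2S)-5,7-dihydroxy-2-(7-hydroxy-2,2-dimethyl-2H-chromen-6-yl)-8-[3-methyl-3-(triethylsilyloxy)butyl]chroman-4-one | CC(C)(O[Si](CC)(CC)CC)CCc1c(O)cc(O)c2c1O[C@H](c1cc3c(cc1O)OC(C)(C)C=C3)CC2=O
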